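**Plan**

1. Retrosynthesis: first the C18–O ester bond and the two silyl ethers are cut; then, with a C1=C2 double bond placed in ring A, the bonds C3–C4 and C5–C10 are cut together, which opens rings A and B to an acyclic (E,E)-trienal; then C1–C2 and C10–C20 (diene from a terminal alkyne C10≡C1) and C9–C11 (epoxide opening).
2. Building blocks: a C11–C15 Grignard reagent from (R)-methyl hydrogen 3-methylglutarate, the 2,3-epoxide of nerol, and angelic acid for the ester.
3. Forward: the side chain is joined at C9; the C10 end becomes alkyne, alkenyl iodide and (E)-diene; the prenyl end is oxidised before the diene exists and becomes the (E)-2-methylenal; rings A and B then close together in one intramolecular Diels–Alder step; reduction, hydrogenation, angeloylation and desilylation finish.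
4. Stereochemistry: C13 comes from the glutarate; C8 and C9 come from Sharpless epoxidation of the Z-alkene of nerol with D-(−)-diethyl tartrate and SN2 inversion at C9; C4, C5 and C10 come from the two alkene geometries and the endo chair transition state, relayed from C8 and C9.
5. Enabling feature: ring A holds the quaternary carbons C4 and C10 on either side of C5, so a C1=C2 double bond turns ring A into a cyclohexene whose bonds C3–C4 and C5–C10 are the two σ-bonds of a [4+2] cycloaddition, while the tether C6–C9 closes ring B in the same event.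

Key step: step 14

Remark: labdane numbers (C1–C20) are used for all intermediates, and the target is read as the ent-labdane (4S,5S,8S,9S,10R,13S), in which C18 is the oxymethyl group on C4 that is cis to H5 and trans to the C20 methyl.

**Step 1**
Reactants: 1 (R)-5-methoxy-3-methyl-5-oxopentanoic acid
Product: 2 methyl (R)-5-hydroxy-3-methylpentanoate
Conditions: BH3·SMe2 (1.2 equiv), THF, 0 °C → rt; MeOH quench; crude product used at once
Reagents that add atoms: none
Why: Borane reduces a free carboxylic acid through its acyloxyborane far faster than it touches a methyl ester (chemoselective borane reduction), so only the acid end, the future C15, becomes the primary alcohol while the non-enolisable C13 stereocentre is left as it is.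

**Step 2**
Reactants: 2 methyl (R)-5-hydroxy-3-methylpentanoate
Product: 3 methyl (R)-5-[(tert-butyldimethylsilyl)oxy]-3-methylpentanoate
Conditions: TBSCl (1.2 equiv), imidazole (2.5 equiv), CH2Cl2, 0 °C → rt
Reagents that add atoms: tert-butyldimethylsilyl chloride, CC(C)(C)[Si](C)(C)Cl
Why: Imidazole-promoted silylation of the unhindered primary alcohol is fast and traps the hydroxy ester before it can close to the δ-lactone, and the tert-butyldimethylsilyl ether then guards C15–O up to the last step.

**Step 3**
Reactants: 3 methyl (R)-5-[(tert-butyldimethylsilyl)oxy]-3-methylpentanoate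
Product: 4 (S)-5-[(tert-butyldimethylsilyl)oxy]-3-methylpentan-1-ol
Conditions: LiAlH4 (1.0 equiv), Et2O, 0 °C; aqueous NaOH work-up
Reagents that add atoms: none
Why: LiAlH4 reduces the methyl ester to the primary alcohol (ester hydride reduction) at 0 °C without touching the silyl ether, which brings the former ester carbon, the future C11, to the alcohol level (the descriptor changes only through the priority rules).

**Step 4**
Reactants: 4 (S)-5-[(tert-butyldimethylsilyl)oxy]-3-methylpentan-1-ol
Product: 5 (R)-[(5-bromo-3-methylpentyl)oxy](tert-butyl)dimethylsilane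
Conditions: CBr4 (1.3 equiv), PPh3 (1.35 equiv), 2,6-lutidine (0.2 equiv), CH2Cl2, 0 °C
Reagents that add atoms: carbon tetrabromide, BrC(Br)(Br)Br
Why: The Appel reaction replaces the primary hydroxyl by bromide through the alkoxyphosphonium ion under nearly neutral, buffered conditions that the silyl ether tolerates, and no stereocentre takes part.

**Step 5**
Reactants: 6 nerol
Product: 7 (2R,3S)-2,3-epoxynerol
Conditions: Ti(OiPr)4 (5 mol%), D-(−)-diethyl tartrate (7 mol%), t-BuOOH (2.0 equiv, anhydrous), powdered 4 Å molecular sieves, CH2Cl2, −20 °C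
Reagents that add atoms: tert-butyl hydroperoxide, CC(C)(C)OO
Why: In the Sharpless asymmetric epoxidation the catalyst formed from Ti(OiPr)4 and the tartrate binds the allylic alcohol and the hydroperoxide and delivers oxygen to one face of the C2=C3 bond only, D-(−)-diethyl tartrate giving the (2R,3S)-oxide (the mirror image of the oxide formed with the L-(+)-ester), which fixes the future C8 and, before its inversion, the future C9, while the isolated 6,7-alkene has no directing hydroxyl and stays intact.

**Step 6**
Reactants: 5 (R)-[(5-bromo-3-methylpentyl)oxy](tert-butyl)dimethylsilane; 7 (2R,3S)-2,3-epoxynerol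
Product: 10 (2S,3S)-2-{(3S)-5-[(tert-butyldimethylsilyl)oxy]-3-methylpentyl}-3,7-dimethyloct-6-ene-1,3-diol, via Grignard reagent 8 (not isolated), via bromomagnesium alkoxide 9 (not isolated)
Conditions: 5 (1.8 equiv), Mg, 1,2-dibromoethane (cat.), THF, 40 °C; separately 7, MeMgBr (1.0 equiv), THF, −40 °C; CuI (15 mol%), then the solution of 8, −40 → −10 °C; aqueous NH4Cl
Reagents that add atoms: none
Why: In this CuI-catalysed Grignard opening of a 2,3-epoxy alcohol the fully substituted C3 is closed to SN2 attack, so the cuprate formed from 8 and CuI enters at C2 with inversion and gives the 1,3-diol, which turns the cis-epoxide into the (2S,3S) pair that becomes C9 and C8, while prior deprotonation with MeMgBr spares reagent 8 and the low temperature keeps Payne rearrangement slow.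

**Step 7**
Reactants: 10 (2S,3S)-2-{(3S)-5-[(tert-butyldimethylsilyl)oxy]-3-methylpentyl}-3,7-dimethyloct-6-ene-1,3-diol
Product: 11 (2S,3S)-2-{(3S)-5-[(tert-butyldimethylsilyl)oxy]-3-methylpentyl}-3,7-dimethyl-1,3-bis[(triethylsilyl)oxy]oct-6-ene
Conditions: TESOTf (2.6 equiv), 2,6-lutidine (4 equiv), CH2Cl2, −78 → 0 °C
Reagents that add atoms: triethylsilyl trifluoromethanesulfonate, CC[Si](CC)(CC)OS(=O)(=O)C(F)(F)F
Why: The silyl triflate with 2,6-lutidine is reactive enough to silylate the hindered tertiary hydroxyl on the future C8 as well as the primary one, which protects C8–O against the Lewis acids of the later steps without touching any stereocentre.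

**Step 8**
Reactants: 11 (2S,3S)-2-{(3S)-5-[(tert-butyldimethylsilyl)oxy]-3-methylpentyl}-3,7-dimethyl-1,3-bis[(triethylsilyl)oxy]oct-6-ene
Product: 12 (2R,3S)-2-{(3S)-5-[(tert-butyldimethylsilyl)oxy]-3-methylpentyl}-3,7-dimethyl-3-[(triethylsilyl)oxy]oct-6-enal
Conditions: (COCl)2, DMSO, CH2Cl2, −78 → −35 °C; then Et3N, −78 → 0 °C
Reagents that add atoms: none
Why: Under Swern conditions the chlorodimethylsulfonium ion attacks only the unhindered primary triethylsilyl ether, chloride removes the silyl group and the alkoxysulfonium ylide collapses to the aldehyde (Swern oxidation with direct cleavage of a primary silyl ether), whereas the tertiary triethylsilyl and the tert-butyldimethylsilyl ethers stay, and the cold, brief contact with amine base preserves the α-stereocentre C9.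

**Step 9**
Reactants: 12 (2R,3S)-2-{(3S)-5-[(tert-butyldimethylsilyl)oxy]-3-methylpentyl}-3,7-dimethyl-3-[(triethylsilyl)oxy]oct-6-enal
Product: 13 tert-butyl{[(3S,6S,7S)-6-ethynyl-3,7,11-trimethyl-7-[(triethylsilyl)oxy]dodec-10-en-1-yl]oxy}dimethylsilane
Conditions: dimethyl (1-diazo-2-oxopropyl)phosphonate (1.5 equiv), K2CO3 (2 equiv), MeOH, 0 °C → rt
Reagents that add atoms: dimethyl (1-diazo-2-oxopropyl)phosphonate, CC(=O)C(=[N+]=[N-])P(=O)(OC)OC
Why: In the Seyferth–Gilbert homologation with the Ohira–Bestmann reagent the diazomethylphosphonate anion released by methanolysis adds to the aldehyde, and loss of dimethyl phosphate and dinitrogen with a 1,2-hydride shift of the alkylidene carbene gives the terminal alkyne C10≡C1 under carbonate conditions mild enough to leave C9 and the β-silyloxy group in place.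

**Step 10**
Reactants: 13 tert-butyl{[(3S,6S,7S)-6-ethynyl-3,7,11-trimethyl-7-[(triethylsilyl)oxy]dodec-10-en-1-yl]oxy}dimethylsilane
Product: 15 (2E,6S,7S,10S)-12-[(tert-butyldimethylsilyl)oxy]-7-ethynyl-2,6,10-trimethyl-6-[(triethylsilyl)oxy]dodec-2-en-1-ol, via enal 14 (not isolated)
Conditions: SeO2 (0.3 equiv), t-BuOOH (3 equiv), salicylic acid (0.1 equiv), CH2Cl2, 0 °C → rt; then NaBH4 (0.5 equiv), MeOH, 0 °C
Reagents that add atoms: selenium dioxide, O=[Se]=O; tert-butyl hydroperoxide, CC(C)(C)OO
Why: Catalytic SeO2 with t-BuOOH oxidises the electron-rich trisubstituted alkene by an ene reaction and [2,3]-sigmatropic shift at the methyl group trans to the chain, which gives the (E)-allylic alcohol (Riley allylic oxidation) while the hindered tertiary propargylic C–H and the silyl ethers react far more slowly, and NaBH4 returns the over-oxidised portion, enal 14, to alcohol 15 in the same flask.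

**Step 11**
Reactants: 15 (2E,6S,7S,10S)-12-[(tert-butyldimethylsilyl)oxy]-7-ethynyl-2,6,10-trimethyl-6-[(triethylsilyl)oxy]dodec-2-en-1-ol
Product: 17 (2E,6S,7S,10S)-12-[(tert-butyldimethylsilyl)oxy]-7-[(E)-1-iodoprop-1-en-2-yl]-2,6,10-trimethyl-6-[(triethylsilyl)oxy]dodec-2-en-1-ol, via alkenylalane 16 (not isolated)
Conditions: Me3Al (4 equiv), Cp2ZrCl2 (0.5 equiv), CH2Cl2, 0 °C → rt; then I2 (1.3 equiv), THF, −30 °C
Reagents that add atoms: trimethylaluminium, C[Al](C)C; iodine, [I][I]
Why: In the Cp2ZrCl2-catalysed carboalumination of a terminal alkyne (Negishi carboalumination) methyl and aluminium add syn with the metal at the terminal carbon, so iodinolysis with retention gives the (E)-2-methylalkenyl iodide in which C9 and iodine are trans and C20 sits on C10, the hydroxyl being masked in the flask as its O–AlMe2 derivative and the trisubstituted alkene being inert to the reagent.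

**Step 12**
Reactants: 17 (2E,6S,7S,10S)-12-[(tert-butyldimethylsilyl)oxy]-7-[(E)-1-iodoprop-1-en-2-yl]-2,6,10-trimethyl-6-[(triethylsilyl)oxy]dodec-2-en-1-ol
Product: 18 (2E,6S,7S,8E)-7-{(3S)-5-[(tert-butyldimethylsilyl)oxy]-3-methylpentyl}-2,6,8-trimethyl-6-[(triethylsilyl)oxy]undeca-2,8,10-trien-1-ol
Conditions: tributyl(vinyl)stannane (1.5 equiv), PdCl2(MeCN)2 (5 mol%), DMF, rt
Reagents that add atoms: tributyl(vinyl)stannane, C=C[Sn](CCCC)(CCCC)CCCC
Why: The Stille coupling (oxidative addition of the alkenyl iodide to zerovalent palladium, transmetalation from the stannane, reductive elimination) joins C1 to the vinyl unit C2=C3 with retention of geometry, so the (E)-diene with the C20 methyl on the inside is obtained under neutral conditions that leave the free allylic alcohol and the silyl ethers alone.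

**Step 13**
Reactants: 18 (2E,6S,7S,8E)-7-{(3S)-5-[(tert-butyldimethylsilyl)oxy]-3-methylpentyl}-2,6,8-trimethyl-6-[(triethylsilyl)oxy]undeca-2,8,10-trien-1-ol
Product: 19 (2E,6S,7S,8E)-7-{(3S)-5-[(tert-butyldimethylsilyl)oxy]-3-methylpentyl}-2,6,8-trimethyl-6-[(triethylsilyl)oxy]undeca-2,8,10-trienal
Conditions: activated MnO2 (20 equiv), CH2Cl2, rt; filtered and used directly
Reagents that add atoms: none
Why: Activated MnO2 oxidises allylic alcohols selectively to enals on its surface without isomerising the trisubstituted alkene, which delivers the (E)-2-methylenal dienophile while the diene and the silyl ethers are unaffected.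

**Step 14**
Reactants: 19 (2E,6S,7S,8E)-7-{(3S)-5-[(tert-butyldimethylsilyl)oxy]-3-methylpentyl}-2,6,8-trimethyl-6-[(triethylsilyl)oxy]undeca-2,8,10-trienal
Product: 20 (4S,5S,8S,9S,10R,13S)-15-[(tert-butyldimethylsilyl)oxy]-8-[(triethylsilyl)oxy]-ent-labd-1-en-18-al
Conditions: Me2AlCl (1.5 equiv, 1 M in hexanes), CH2Cl2, −78 → −20 °C; aqueous potassium sodium tartrate quench
Reagents that add atoms: none
Why: Me2AlCl coordinates the formyl oxygen of the (E)-2-methylenal and lowers its LUMO, and the activated C4=C5 bond then adds suprafacially to the s-cis diene C10=C1–C2=C3 in a concerted, asynchronous [4+2] cycloaddition; the closest known reaction type is the Lewis acid-promoted type 1 intramolecular Diels–Alder reaction of 2,8,10-undecatrienals (terminally activated 1,7,9-decatrienes) to trans-fused octalins, including cases that create an angular methyl group. Ring A closes as the new cyclohexene (C10, C1=C2, C3, C4, C5) through the two σ-bonds C3–C4 and C5–C10, and ring B closes in the same event as a six-membered chair (C5 to C10) because the four-carbon tether C6–C9 links dienophile and diene. C4 is set by the (E)-enal geometry (C18 cis to H5), C10 by the (E)-diene geometry (C9 outside, C20 inside) and C5 by the aldehyde-endo, tether-exo arrangement that places H5 anti to C20 and so gives the trans ring fusion. Two selectivities are needed, endo over exo and the diene face that matches C8 and C9: the first rests on the Lewis acid-enhanced endo preference of the complexed formyl group acting together with the chair tether, the second on the chair in which the C11 chain on C9 and the silyloxy group on C8 are equatorial and H9 lies near the diene plane, which minimises allylic strain against the C20 methyl. The inside methyl on C10 and the two quaternary carbons being formed slow the reaction, and this is offset by intramolecularity, a full equivalent of Lewis acid and the absence of any competing dienophile.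

**Step 15**
Reactants: 20 (4S,5S,8S,9S,10R,13S)-15-[(tert-butyldimethylsilyl)oxy]-8-[(triethylsilyl)oxy]-ent-labd-1-en-18-al
Product: 21 (4S,5S,8S,9S,10R,13S)-15-[(tert-butyldimethylsilyl)oxy]-8-[(triethylsilyl)oxy]-ent-labd-1-en-18-ol
Conditions: NaBH4 (1.5 equiv), MeOH/THF, 0 °C
Reagents that add atoms: none
Why: NaBH4 reduces the neopentyl-type aldehyde to the primary alcohol C18–OH (hydride reduction) without affecting the alkene or the silyl ethers, and the quaternary C4 cannot epimerise.

**Step 16**
Reactants: 21 (4S,5S,8S,9S,10R,13S)-15-[(tert-butyldimethylsilyl)oxy]-8-[(triethylsilyl)oxy]-ent-labd-1-en-18-ol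
Product: 22 (4S,5S,8S,9S,10R,13S)-15-[(tert-butyldimethylsilyl)oxy]-8-[(triethylsilyl)oxy]-ent-labdan-18-ol
Conditions: H2 (1 atm), 10% Pd/C, EtOAc, rt
Reagents that add atoms: none
Why: Heterogeneous hydrogenation over Pd/C saturates the cis-disubstituted C1=C2 bond of ring A, which creates no stereocentre, and ethyl acetate as solvent avoids the solvolysis of the triethylsilyl ether that Pd/C promotes in methanol.

**Step 17**
Reactants: 22 (4S,5S,8S,9S,10R,13S)-15-[(tert-butyldimethylsilyl)oxy]-8-[(triethylsilyl)oxy]-ent-labdan-18-ol; 23 angelic acid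
Product: 25 (4S,5S,8S,9S,10R,13S)-15-[(tert-butyldimethylsilyl)oxy]-8-[(triethylsilyl)oxy]-ent-labdan-18-yl (2Z)-2-methylbut-2-enoate, via mixed anhydride 24 (not isolated)
Conditions: 23 (3 equiv), 2,4,6-trichlorobenzoyl chloride (3 equiv), Et3N (3.3 equiv), toluene, rt; then 22, toluene, 75 °C
Reagents that add atoms: none
Why: Acylation through the mixed 2,4,6-trichlorobenzoic anhydride (Yamaguchi-type esterification run without a nucleophilic catalyst) transfers the less hindered angeloyl group to the only free hydroxyl, C18–OH, and leaving out 4-dimethylaminopyridine avoids the addition–elimination pathway that turns angelates into tiglates, so the (Z)-geometry is kept.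

**Step 18**
Reactants: 25 (4S,5S,8S,9S,10R,13S)-15-[(tert-butyldimethylsilyl)oxy]-8-[(triethylsilyl)oxy]-ent-labdan-18-yl (2Z)-2-methylbut-2-enoate
Product: 26 (4S,5S,8S,9S,10R,13S)-8,15-dihydroxy-ent-labdan-18-yl (2Z)-2-methylbut-2-enoate
Conditions: HF·pyridine, pyridine, THF, 0 °C → rt
Reagents that add atoms: none
Why: Buffered HF·pyridine cleaves the primary and the tertiary silyl ether through pentacoordinate fluorosilicates (fluoride desilylation) under conditions in which the angelate neither hydrolyses nor isomerises and the tertiary C8 alcohol does not eliminate, which gives the target.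

**Compound list**

1 | (R)-5-methoxy-3-methyl-5-oxopentanoic acid (methyl hydrogen (R)-3-methylglutarate) | COC(=O)C[C@H](C)CC(=O)O | starting material
2 | methyl (R)-5-hydroxy-3-methylpentanoate | COC(=O)C[C@H](C)CCO | intermediate
3 | methyl (R)-5-[(tert-butyldimethylsilyl)oxy]-3-methylpentanoate | COC(=O)C[C@H](C)CCO[Si](C)(C)C(C)(C)C | intermediate
4 | (S)-5-[(tert-butyldimethylsilyl)oxy]-3-methylpentan-1-ol | OCC[C@H](C)CCO[Si](C)(C)C(C)(C)C | intermediate
5 | (R)-[(5-bromo-3-methylpentyl)oxy](tert-butyl)dimethylsilane | BrCC[C@H](C)CCO[Si](C)(C)C(C)(C)C | intermediate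
6 | nerol, (2Z)-3,7-dimethylocta-2,6-dien-1-ol | CC(C)=CCC/C(C)=C\CO | starting material
7 | (2R,3S)-2,3-epoxynerol, [(2R,3S)-3-methyl-3-(4-methylpent-3-en-1-yl)oxiran-2-yl]methanol | CC(C)=CCC[C@]1(C)O[C@@H]1CO | intermediate
8 | Grignard reagent, (R)-{5-[(tert-butyldimethylsilyl)oxy]-3-methylpentyl}magnesium bromide | Br[Mg]CC[C@H](C)CCO[Si](C)(C)C(C)(C)C | intermediate
9 | bromomagnesium alkoxide of 7, bromo{[(2R,3S)-3-methyl-3-(4-methylpent-3-en-1-yl)oxiran-2-yl]methoxy}magnesium | CC(C)=CCC[C@]1(C)O[C@@H]1CO[Mg]Br | intermediate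
10 | (2S,3S)-2-{(3S)-5-[(tert-butyldimethylsilyl)oxy]-3-methylpentyl}-3,7-dimethyloct-6-ene-1,3-diol | CC(C)=CCC[C@](C)(O)[C@H](CO)CC[C@H](C)CCO[Si](C)(C)C(C)(C)C | intermediate
11 | (2S,3S)-2-{(3S)-5-[(tert-butyldimethylsilyl)oxy]-3-methylpentyl}-3,7-dimethyl-1,3-bis[(triethylsilyl)oxy]oct-6-ene | CC(C)=CCC[C@](C)(O[Si](CC)(CC)CC)[C@H](CO[Si](CC)(CC)CC)CC[C@H](C)CCO[Si](C)(C)C(C)(C)C | intermediate
12 | (2R,3S)-2-{(3S)-5-[(tert-butyldimethylsilyl)oxy]-3-methylpentyl}-3,7-dimethyl-3-[(triethylsilyl)oxy]oct-6-enal | CC(C)=CCC[C@](C)(O[Si](CC)(CC)CC)[C@H](C=O)CC[C@H](C)CCO[Si](C)(C)C(C)(C)C | intermediate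
13 | tert-butyl{[(3S,6S,7S)-6-ethynyl-3,7,11-trimethyl-7-[(triethylsilyl)oxy]dodec-10-en-1-yl]oxy}dimethylsilane | CC(C)=CCC[C@](C)(O[Si](CC)(CC)CC)[C@H](C#C)CC[C@H](C)CCO[Si](C)(C)C(C)(C)C | intermediate
14 | enal, (2E,6S,7S,10S)-12-[(tert-butyldimethylsilyl)oxy]-7-ethynyl-2,6,10-trimethyl-6-[(triethylsilyl)oxy]dodec-2-enal | O=C/C(C)=C/CC[C@](C)(O[Si](CC)(CC)CC)[C@H](C#C)CC[C@H](C)CCO[Si](C)(C)C(C)(C)C | intermediate
15 | (2E,6S,7S,10S)-12-[(tert-butyldimethylsilyl)oxy]-7-ethynyl-2,6,10-trimethyl-6-[(triethylsilyl)oxy]dodec-2-en-1-ol | OC/C(C)=C/CC[C@](C)(O[Si](CC)(CC)CC)[C@H](C#C)CC[C@H](C)CCO[Si](C)(C)C(C)(C)C | intermediate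
16 | alkenylalane, the (E)-1-(dimethylalumanyl)prop-1-en-2-yl compound from 15 with the allylic oxygen bound as O–AlMe2 | C[Al](C)OC/C(C)=C/CC[C@](C)(O[Si](CC)(CC)CC)[C@H](/C(C)=C/[Al](C)C)CC[C@H](C)CCO[Si](C)(C)C(C)(C)C | intermediate
17 | (2E,6S,7S,10S)-12-[(tert-butyldimethylsilyl)oxy]-7-[(E)-1-iodoprop-1-en-2-yl]-2,6,10-trimethyl-6-[(triethylsilyl)oxy]dodec-2-en-1-ol | OC/C(C)=C/CC[C@](C)(O[Si](CC)(CC)CC)[C@H](/C(C)=C/I)CC[C@H](C)CCO[Si](C)(C)C(C)(C)C | intermediate
18 | (2E,6S,7S,8E)-7-{(3S)-5-[(tert-butyldimethylsilyl)oxy]-3-methylpentyl}-2,6,8-trimethyl-6-[(triethylsilyl)oxy]undeca-2,8,10-trien-1-ol | OC/C(C)=C/CC[C@](C)(O[Si](CC)(CC)CC)[C@H](/C(C)=C/C=C)CC[C@H](C)CCO[Si](C)(C)C(C)(C)C | intermediate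
19 | (2E,6S,7S,8E)-7-{(3S)-5-[(tert-butyldimethylsilyl)oxy]-3-methylpentyl}-2,6,8-trimethyl-6-[(triethylsilyl)oxy]undeca-2,8,10-trienal | O=C/C(C)=C/CC[C@](C)(O[Si](CC)(CC)CC)[C@H](/C(C)=C/C=C)CC[C@H](C)CCO[Si](C)(C)C(C)(C)C | intermediate
20 | (4S,5S,8S,9S,10R,13S)-15-[(tert-butyldimethylsilyl)oxy]-8-[(triethylsilyl)oxy]-ent-labd-1-en-18-al | O=C[C@@]1(C)CC=C[C@]2(C)[C@@H]1CC[C@](C)(O[Si](CC)(CC)CC)[C@H]2CC[C@H](C)CCO[Si](C)(C)C(C)(C)C | intermediate
21 | (4S,5S,8S,9S,10R,13S)-15-[(tert-butyldimethylsilyl)oxy]-8-[(triethylsilyl)oxy]-ent-labd-1-en-18-ol | OC[C@@]1(C)CC=C[C@]2(C)[C@@H]1CC[C@](C)(O[Si](CC)(CC)CC)[C@H]2CC[C@H](C)CCO[Si](C)(C)C(C)(C)C | intermediate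
22 | (4S,5S,8S,9S,10R,13S)-15-[(tert-butyldimethylsilyl)oxy]-8-[(triethylsilyl)oxy]-ent-labdan-18-ol | OC[C@@]1(C)CCC[C@]2(C)[C@@H]1CC[C@](C)(O[Si](CC)(CC)CC)[C@H]2CC[C@H](C)CCO[Si](C)(C)C(C)(C)C | intermediate
23 | angelic acid, (2Z)-2-methylbut-2-enoic acid | C/C=C(/C)C(=O)O | starting material
24 | mixed anhydride, (2Z)-2-methylbut-2-enoic 2,4,6-trichlorobenzoic anhydride | C/C=C(/C)C(=O)OC(=O)c1c(Cl)cc(Cl)cc1Cl | intermediate
25 | (4S,5S,8S,9S,10R,13S)-15-[(tert-butyldimethylsilyl)oxy]-8-[(triethylsilyl)oxy]-ent-labdan-18-yl (2Z)-2-methylbut-2-enoate | C/C=C(/C)C(=O)OC[C@@]1(C)CCC[C@]2(C)[C@@H]1CC[C@](C)(O[Si](CC)(CC)CC)[C@H]2CC[C@H](C)CCO[Si](C)(C)C(C)(C)C | intermediate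
26 | CNP0150844.1, (4S,5S,8S,9S,10R,13S)-8,15-dihydroxy-ent-labdan-18-yl (2Z)-2-methylbut-2-enoate | C/C=C(/C)C(=O)OC[C@@]1(C)CCC[C@]2(C)[C@@H]1CC[C@](C)(O)[C@H]2CC[C@H](C)CCO | target

**Step count and risks**

Total step count: 18.
Longest linear sequence: 17 steps (steps 1–4 and 6–18, from 1); the nerol branch runs 14 steps (5–18), and angelic acid enters at step 17.

Steps most likely to fail:

Step 14 (key step). The cycloaddition may be slower than side processes set off by the Lewis acid, namely cationic oligomerisation at the 1,1-disubstituted diene terminus and ionisation of the tertiary silyl ether. The tether may also fold in part through the alternative chair with the C11 chain and the C8 silyloxy group axial; the preference between the two chairs is not large, because the favoured one puts the C8 methyl axial and syn to C20. That would erode the facial selectivity relative to C8 and C9, and exo folding to the cis-fused isomer is a further leak. The fallback replaces substrate control by reagent control. It sets out from 19 and comes back at 20, and no new compound F0 arises. Trienal 19 is cyclised with a chiral cationic oxazaborolidinium Lewis acid, prepared from α,α-diphenylprolinol, o-tolylboroxine and triflimide and used in sub-stoichiometric amount in CH2Cl2 at −78 → −20 °C. This catalyst class is established for Diels–Alder reactions of 2-substituted enals, intramolecular ones included. It activates the enal more strongly than Me2AlCl, holds it s-trans through a formyl C–H···O contact and shields one enal face with an aryl group. Both catalyst enantiomers are accessible, and the one whose open face is the face demanded by C8 and C9 is chosen, so that catalyst and substrate reinforce each other.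

Step 9. Addition of the diazophosphonate anion to the hindered, α-branched carbonyl may be slow enough for enolisation in K2CO3/MeOH to compete, which would epimerise C9 or expel the C8 silyloxy group by β-elimination. The fallback is the Corey–Fuchs sequence, in which the aldehyde never meets a base. It sets out from 12 and comes back at 13. Treatment of 12 with CBr4, PPh3 and Zn in CH2Cl2 at 0 °C should give the 1,1-dibromoalkene F1 by a Wittig-type olefination. n-BuLi (2.1 equiv) in THF at −78 °C then effects bromine–lithium exchange and Fritsch–Buttenberg–Wiechell rearrangement to the lithium acetylide F2, which aqueous NH4Cl protonates to alkyne 13.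

Step 17. Acylation of the neopentyl-type C18 hydroxyl is slow, and at 75 °C reversible conjugate addition of chloride or carboxylate to the mixed anhydride may isomerise the angeloyl group to the tigloyl group. The fallback builds the Z-alkene on the ester and does not transfer it. It sets out from 22 and comes back at 25. Esterification of 22 with 2-[bis(2,2,2-trifluoroethoxy)phosphoryl]propanoic acid (DCC, DMAP, CH2Cl2, rt) gives the phosphonopropanoate F3, which has no alkene to isomerise. Deprotonation with KN(SiMe3)2 and 18-crown-6 in THF at −78 °C gives its potassium carbanion F4, and Still–Gennari olefination with acetaldehyde then forms the (Z)-2-methylbut-2-enoate 25 under kinetic control.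

**Further compounds**

F0 | step 14 | none | none
F1 | step 9 | tert-butyl{[(3S,6S,7S)-6-(2,2-dibromoethenyl)-3,7,11-trimethyl-7-[(triethylsilyl)oxy]dodec-10-en-1-yl]oxy}dimethylsilane | CC(C)=CCC[C@](C)(O[Si](CC)(CC)CC)[C@H](C=C(Br)Br)CC[C@H](C)CCO[Si](C)(C)C(C)(C)C
F2 | step 9 | lithium acetylide of 13 | CC(C)=CCC[C@](C)(O[Si](CC)(CC)CC)[C@H](C#C[Li])CC[C@H](C)CCO[Si](C)(C)C(C)(C)C
F3 | step 17 | (4S,5S,8S,9S,10R,13S)-15-[(tert-butyldimethylsilyl)oxy]-8-[(triethylsilyl)oxy]-ent-labdan-18-yl 2-[bis(2,2,2-trifluoroethoxy)phosphoryl]propanoate (both epimers at the phosphonate α-carbon) | CC(C(=O)OC[C@@]1(C)CCC[C@]2(C)[C@@H]1CC[C@](C)(O[Si](CC)(CC)CC)[C@H]2CC[C@H](C)CCO[Si](C)(C)C(C)(C)C)P(=O)(OCC(F)(F)F)OCC(F)(F)F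
F4 | step 17 | potassium carbanion of F3 | C[C-](C(=O)OC[C@@]1(C)CCC[C@]2(C)[C@@H]1CC[C@](C)(O[Si](CC)(CC)CC)[C@H]2CC[C@H](C)CCO[Si](C)(C)C(C)(C)C)P(=O)(OCC(F)(F)F)OCC(F)(F)F.[K+]
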